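The furan (O1, C2–C5) is cut at three bonds: C3–CH3, C4–C5 and O1–C5. The cut exploits the fact that methyl-bearing C3 sits beside oxygen-bearing C2 while C4 carries only hydrogen. A propargylic carbinol (C2–O1 next to a C3≡C4 triple bond) can therefore steer a methyl Grignard onto C3 and leave magnesium on C4. One flask adds the methyl group, acylates C4 with a hexanoyl Weinreb amide (C5 plus pentyl) and, on acidic work-up, closes and aromatises the ring. The precursor is a racemic terminal alkynol whose twelve-methylene chain ends in a bicyclic OBO orthoester masking the carboxyl group. It is reached in four steps from a C14 diacid half-ester.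

Key step: step 5

Abbreviation: OBO = 4-methyl-2,6,7-trioxabicyclo[2.2.2]octan-1-yl. The target has no stereocentre. All orthoester-bearing compounds are purified on Et3N-deactivated silica.

Remark on the chemistry: in the acidic work-up of step 5, ring closure and orthoester opening are assumed to run side by side, so 12 and 13 are drawn with the orthoester still closed.

Step 1
Reactants: 1 14-methoxy-14-oxotetradecanoic acid; 2 (3-methyloxetan-3-yl)methanol
Product: 3 1-methyl 14-[(3-methyloxetan-3-yl)methyl] tetradecanedioate
Conditions: DCC (1.1 equiv), DMAP (0.1 equiv), CH2Cl2, 0 °C → rt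
Reagents that add atoms: (3-methyloxetan-3-yl)methanol 2, CC1(CO)COC1
Why: Steglich esterification joins an unhindered acid and a primary alcohol under near-neutral conditions, so the methyl ester and the acid-sensitive oxetane should both survive.

Step 2
Reactants: 3 1-methyl 14-[(3-methyloxetan-3-yl)methyl] tetradecanedioate
Product: 4 methyl 13-(OBO)tridecanoate
Conditions: BF3·OEt2 (0.25 equiv), CH2Cl2, −15 °C → rt; Et3N quench
Reagents that add atoms: none
Why: OBO orthoester synthesis by Lewis acid-catalysed oxetanyl ester rearrangement, in which BF3 activates the oxetane oxygen, the neighbouring ester carbonyl opens the four-membered ring and the freed alkoxide closes the bicycle, whereas the distant methyl ester has no oxetane within reach and stays unchanged.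

Step 3
Reactants: 4 methyl 13-(OBO)tridecanoate
Product: 5 13-(OBO)tridecanal
Conditions: i-Bu2AlH (1.1 equiv), toluene/CH2Cl2, −78 °C; MeOH, then aq. potassium sodium tartrate
Reagents that add atoms: none
Why: Partial ester reduction with i-Bu2AlH, in which only one hydride is transferred at −78 °C before the non-acidic quench, should stop at the aldehyde and leave the orthoester, inert to hydride at this temperature, closed.

Step 4
Reactants: 5 13-(OBO)tridecanal; 6 ethynylmagnesium bromide
Product: 7 racemic 15-(OBO)pentadec-1-yn-3-ol
Conditions: HC≡CMgBr (1.5 equiv, 0.5 M in THF), THF, −20 → 0 °C; aq. NH4Cl brought to pH 8 with NH3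
Reagents that add atoms: ethynylmagnesium bromide 6, C#C[Mg]Br
Why: Grignard 1,2-addition of an alkynyl nucleophile to an unhindered aliphatic aldehyde leaves the orthoester untouched, and the new carbinol centre forms as a racemate, which does not matter because this carbon becomes the planar C2 of the furan.

Step 5
Reactants: 7 racemic 15-(OBO)pentadec-1-yn-3-ol; 8 methylmagnesium bromide; 9 N-methoxy-N-methylhexanamide
Product: 14 3-hydroxy-2-(hydroxymethyl)-2-methylpropyl 13-(3-methyl-5-pentylfuran-2-yl)tridecanoate, via oxamagnesacycle 10 (not isolated), via tetrahedral Weinreb adduct 11 (not isolated), via (Z)-hydroxy enone 12 (not isolated), via cyclic hemiketal 13 (not isolated)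
Conditions: MeMgBr (3.0 equiv, 3 M in Et2O), CuI (0.2 equiv), THF, −20 °C → rt; 9 (3.0 equiv), 0 °C → rt; 1 M aq. HCl/THF, 0 °C → rt, argon
Reagents that add atoms: methylmagnesium bromide 8, C[Mg]Br; N-methoxy-N-methylhexanamide 9, CCCCCC(=O)N(C)OC; water, O
Why: MeMgBr first deprotonates the hydroxyl of 7, and a methylcopper species generated from CuI then adds across C3≡C4 while magnesium stays bound to the alkoxide oxygen, so methyl lands on the carbinol-side carbon C3 and the metal on the terminal carbon C4, giving the five-membered chelate 10 by net anti addition. The C4–Mg bond of 10 attacks amide 9 in a Weinreb ketone synthesis (C4–C5), and adduct 11 resists a second addition until the quench. Dilute acid releases enone 12, whose hydroxyl and ketone are cis, so O1 closes on C5 in the 5-exo-trig mode to hemiketal 13 and loss of water aromatises the ring, while the same acid adds water to the orthoester and opens it to the diol ester. The closest known reaction type is the alkoxide-directed carbomagnesiation of propargylic alcohols with trapping by a formamide or CO2, which gives furans and butenolides, and a Weinreb amide is the ketone-level counterpart of the formamide trap. No stereocentre survives, since the carbinol carbon of 7 and the hemiketal carbon of 13 both become sp2. The step needs regioselectivity and anti selectivity in the methyl/magnesium addition, and both are secured by the C2 alkoxide, which holds magnesium on its own side of the new double bond.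

Step 6
Reactants: 14 3-hydroxy-2-(hydroxymethyl)-2-methylpropyl 13-(3-methyl-5-pentylfuran-2-yl)tridecanoate
Product: 16 13-(3-methyl-5-pentylfuran-2-yl)tridecanoic acid, via lithium carboxylate 15 (not isolated)
Conditions: LiOH (4 equiv), degassed THF/MeOH/H2O, rt; 0.5 M aq. HCl to pH 4–5, 0 °C, argon
Reagents that add atoms: lithium hydroxide, [Li+].[OH-]
Why: Saponification of a primary alkyl ester, to which the furan is inert, completes the usual two-stage release of an OBO-masked acid, and acidification only to pH 4–5 in the cold under argon should spare the electron-rich ring.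

Compound list
1 | 14-methoxy-14-oxotetradecanoic acid (monomethyl tetradecanedioate) | COC(=O)CCCCCCCCCCCCC(=O)O | starting material
2 | (3-methyloxetan-3-yl)methanol | CC1(CO)COC1 | starting material
3 | 1-methyl 14-[(3-methyloxetan-3-yl)methyl] tetradecanedioate | COC(=O)CCCCCCCCCCCCC(=O)OCC1(C)COC1 | intermediate
4 | methyl 13-(4-methyl-2,6,7-trioxabicyclo[2.2.2]octan-1-yl)tridecanoate | COC(=O)CCCCCCCCCCCCC12OCC(C)(CO1)CO2 | intermediate
5 | 13-(4-methyl-2,6,7-trioxabicyclo[2.2.2]octan-1-yl)tridecanal | O=CCCCCCCCCCCCCC12OCC(C)(CO1)CO2 | intermediate
6 | ethynylmagnesium bromide | C#C[Mg]Br | starting material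
7 | racemic 15-(4-methyl-2,6,7-trioxabicyclo[2.2.2]octan-1-yl)pentadec-1-yn-3-ol | C#CC(O)CCCCCCCCCCCCC12OCC(C)(CO1)CO2 | intermediate
8 | methylmagnesium bromide | C[Mg]Br | starting material
9 | N-methoxy-N-methylhexanamide | CCCCCC(=O)N(C)OC | starting material
10 | oxamagnesacycle, racemic 4-methyl-5-[12-(OBO)dodecyl]-2,5-dihydro-1,2-oxamagnesole (Mg bonded to O1 and to vinylic C4 of the future furan), formed in the flask | CC1=C[Mg]OC1CCCCCCCCCCCCC23OCC(C)(CO2)CO3 | intermediate
11 | tetrahedral Weinreb adduct, 4-[methoxy(methyl)amino]-6-methyl-7-[12-(OBO)dodecyl]-4-pentyl-4,7-dihydro-1,3,2-dioxamagnesepine, diastereomer mixture, formed in the flask | CCCCCC1(N(C)OC)C=C(C)C(CCCCCCCCCCCCC23OCC(C)(CO2)CO3)O[Mg]O1 | intermediate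
12 | racemic (Z)-9-hydroxy-8-methyl-21-(OBO)henicos-7-en-6-one, formed in the flask | CCCCCC(=O)/C=C(/C)C(O)CCCCCCCCCCCCC12OCC(C)(CO1)CO2 | intermediate
13 | cyclic hemiketal, 4-methyl-5-[12-(OBO)dodecyl]-2-pentyl-2,5-dihydrofuran-2-ol, diastereomer mixture, formed in the flask | CCCCCC1(O)C=C(C)C(CCCCCCCCCCCCC23OCC(C)(CO2)CO3)O1 | intermediate
14 | 3-hydroxy-2-(hydroxymethyl)-2-methylpropyl 13-(3-methyl-5-pentylfuran-2-yl)tridecanoate | CCCCCc1cc(C)c(CCCCCCCCCCCCC(=O)OCC(C)(CO)CO)o1 | intermediate
15 | lithium 13-(3-methyl-5-pentylfuran-2-yl)tridecanoate, formed in the flask | CCCCCc1cc(C)c(CCCCCCCCCCCCC(=O)[O-])o1.[Li+] | intermediate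
16 | 13-(3-methyl-5-pentylfuran-2-yl)tridecanoic acid (achiral) | CCCCCc1cc(C)c(CCCCCCCCCCCCC(=O)O)o1 | target

Total step count: 6. Longest linear sequence: 6 steps (1 → 16).

Steps most likely to fail

**Step 5.**
- **What may go wrong:** Metalation of the acetylenic C–H may compete with methyl transfer, which is why a third equivalent of MeMgBr is held in reserve. The addition may stall on the secondary carbinol. The chelated vinylmagnesium may also be acylated too slowly while surplus methyl Grignard uses up the amide.
- **Fallback:** It sets out from 7 and comes back at 12. It forms the same three bonds in another order and with reversed polarity at C3.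
- Double deprotonation of 7 (n-BuLi, 2.1 equiv, THF, −78 °C) and acylation of the acetylide with 9, quenched with NaH2PO4/Na2HPO4 buffer at pH 7, should give racemic 9-hydroxy-21-(4-methyl-2,6,7-trioxabicyclo[2.2.2]octan-1-yl)henicos-7-yn-6-one F1.
- Conjugate addition of Me2CuLi (from MeLi and CuI, 2.5 equiv, THF, −78 °C) then places methyl on the β-carbon C3. Syn addition leaves carbinol and ketone on the same side of the alkene, which is 12, and the dilute acid of step 5 carries 12 on to 14.
- Any E isomer arising from equilibration of the allenolate should be drawn into the furan by the same acid, because acid-catalysed isomerisation and cyclodehydration of E γ-hydroxy enones is known chemistry.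

**Step 3.**
- **What may go wrong:** Over-reduction to the alcohol level, or hydride delivery to the orthoester after coordination of aluminium to one of its oxygens.
- **Fallback:** It sets out from 4 and comes back at 5. It replaces the partial reduction by a full reduction and a separate oxidation.
- LiAlH4 (THF, 0 °C, work-up with H2O and aq. NaOH) should give 13-(4-methyl-2,6,7-trioxabicyclo[2.2.2]octan-1-yl)tridecan-1-ol F2.
- A Parikh–Doering oxidation (SO3·pyridine, DMSO, Et3N, CH2Cl2, 0 °C), basic throughout, should then return 5.

**Step 6.**
- **What may go wrong:** Air oxidation or acid-induced opening of the electron-rich trialkylfuran during acidification and isolation of the free acid.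
- **Fallback:** It sets out from 14 and comes back at 16. It avoids both strong base and mineral acid.
- Transesterification (K2CO3, MeOH, rt) should give methyl 13-(3-methyl-5-pentylfuran-2-yl)tridecanoate F3, which can be purified on silica.
- Hydrolysis with immobilised Candida antarctica lipase B (NaH2PO4/Na2HPO4 buffer pH 7, t-BuOH cosolvent, 35 °C, argon) should then release 16 at neutral pH.

Further compounds
F1 | step 5 | racemic 9-hydroxy-21-(4-methyl-2,6,7-trioxabicyclo[2.2.2]octan-1-yl)henicos-7-yn-6-one | CCCCCC(=O)C#CC(O)CCCCCCCCCCCCC12OCC(C)(CO1)CO2
F2 | step 3 | 13-(4-methyl-2,6,7-trioxabicyclo[2.2.2]octan-1-yl)tridecan-1-ol | OCCCCCCCCCCCCCC12OCC(C)(CO1)CO2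
F3 | step 6 | methyl 13-(3-methyl-5-pentylfuran-2-yl)tridecanoate | CCCCCc1cc(C)c(CCCCCCCCCCCCC(=O)OC)o1
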